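**Plan**

- Retrosynthetic cuts, in order: O1–C2 (ring C, oxa-Michael); C4a–C8a (ring A, pyrone-to-arene Claisen); the bond from the pyrone 6-methyl carbon to the cinnamoyl carbonyl (future C4a–C4); the bond from pyrone C3 to the side-chain methylene (future C8–CH2); the prenyl–CH bond of the side chain.
- Enabling feature: ring A is a 2-acylphloroglucinol (oxygen on C5, C7 and C8a, acyl carbon C4 on C4a, chain on C8). It is therefore an isomer of a 3-alkyl-4-hydroxy-6-(2-oxoalkyl)-2-pyrone, whose lactone carbon C2 becomes C8a and whose ketone-flanked methylene becomes C4a.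
- Forward order: side-chain aldehyde, then attachment to C3 of 4-hydroxy-6-methyl-2-pyrone, then ring B as a cinnamoyl Weinreb amide on the 6-methyl group, then ring A with Mg(OMe)2, then ring C last.
- Stereochemistry: the methyl-bearing centre comes from (S)-4-methyloxolan-2-one, the neighbouring centre from anti (trans) enolate prenylation of that lactone, and C2 from a catalyst-controlled oxa-Michael addition.

Key step: step 9

Assumption: which pseudo-enantiomer of the cinchona thiourea gives the (2S) series cannot be predicted with certainty; the catalyst, quinidine- or quinine-derived, that furnishes this series in a trial closure is the one used in step 11.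

Assumption: (S)-4-methyloxolan-2-one, 4-hydroxy-6-methyl-2H-pyran-2-one and the Weinreb phosphonate are taken as purchasable; the side-chain alcohol is carried as a tert-butyldimethylsilyl (TBS) ether instead of an acetal so that the final acid treatment can stay mild.

**Route**

Step 1
Reactants: 1 (S)-4-methyloxolan-2-one; 2 prenyl bromide (1-bromo-3-methylbut-2-ene)
Product: 3 (3S,4S)-4-methyl-3-(3-methylbut-2-en-1-yl)oxolan-2-one
Conditions: LiN(iPr)2, THF, −78 °C; then 2, −78 → −30 °C
Reagents that add atoms: none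
Why: Alkylation of the lithium enolate of a 4-substituted butyrolactone, in which the allylic bromide should approach the face opposite the C4 methyl group and so set C3 trans to it (3S) under substrate control.

Step 2
Reactants: 3 (3S,4S)-4-methyl-3-(3-methylbut-2-en-1-yl)oxolan-2-one
Product: 4 (2S,3S)-4-hydroxy-N-methoxy-N,3-dimethyl-2-(3-methylbut-2-en-1-yl)butanamide
Conditions: MeNH(OMe)·HCl, AlMe3, CH2Cl2, 0 → 25 °C; aq. potassium sodium tartrate
Reagents that add atoms: N,O-dimethylhydroxylamine hydrochloride, CNOC.Cl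
Why: Weinreb aminolysis of the lactone by the aluminium amide formed in the flask cleaves only the acyl–oxygen bond, so both stereocentres stay untouched and the two chain ends become different functions.

Step 3
Reactants: 4 (2S,3S)-4-hydroxy-N-methoxy-N,3-dimethyl-2-(3-methylbut-2-en-1-yl)butanamide
Product: 5 (2S,3S)-4-[(tert-butyldimethylsilyl)oxy]-N-methoxy-N,3-dimethyl-2-(3-methylbut-2-en-1-yl)butanamide
Conditions: TBSCl, imidazole, DMF, 0 → 25 °C (crude 4 used at once)
Reagents that add atoms: tert-butyldimethylsilyl chloride, CC(C)(C)[Si](C)(C)Cl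
Why: Imidazole-promoted silylation of the primary alcohol forestalls relactonisation and gives an ether that tolerates the later amide bases and methoxide.

Step 4
Reactants: 5 (2S,3S)-4-[(tert-butyldimethylsilyl)oxy]-N-methoxy-N,3-dimethyl-2-(3-methylbut-2-en-1-yl)butanamide
Product: 6 (2S,3S)-4-[(tert-butyldimethylsilyl)oxy]-3-methyl-2-(3-methylbut-2-en-1-yl)butanal
Conditions: iBu2AlH, THF, −78 °C; aq. potassium sodium tartrate, 0 °C; used without storage
Reagents that add atoms: none
Why: Hydride reduction of a Weinreb amide stops at the chelated tetrahedral aluminate, which releases the aldehyde only on work-up, and the cold neutral work-up should leave the α-centre intact.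

Step 5
Reactants: 6 (2S,3S)-4-[(tert-butyldimethylsilyl)oxy]-3-methyl-2-(3-methylbut-2-en-1-yl)butanal; 7 4-hydroxy-6-methyl-2H-pyran-2-one
Product: 9 3-[(2R,3S)-4-[(tert-butyldimethylsilyl)oxy]-3-methyl-2-(3-methylbut-2-en-1-yl)butyl]-4-hydroxy-6-methyl-2H-pyran-2-one, via alkylidene pyrandione 8 (not isolated)
Conditions: diethyl 2,6-dimethyl-1,4-dihydropyridine-3,5-dicarboxylate (Hantzsch ester, 1.1 equiv), L-proline (20 mol %), CH2Cl2, 25 °C
Reagents that add atoms: none
Why: Three-component reductive alkylation, in which a proline-mediated Knoevenagel condensation at the acidic pyrone C3–H gives alkylidene pyrandione 8 and the dihydropyridine reduces it by conjugate hydride transfer; no stereocentre is formed, and the former aldehyde α-centre is expected to persist because hydride transfer is fast.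

Step 6
Reactants: 10 2,4-dihydroxybenzaldehyde
Product: 11 2,4-bis(methoxymethoxy)benzaldehyde
Conditions: MOMCl (2.6 equiv), iPr2NEt, CH2Cl2, 0 → 25 °C
Reagents that add atoms: chloromethyl methyl ether, COCCl
Why: Twofold Williamson-type O-alkylation of the phenols gives acetal ethers that survive amide bases and methoxide and are removed by dilute acid.

Step 7
Reactants: 11 2,4-bis(methoxymethoxy)benzaldehyde; 12 diethyl {2-[methoxy(methyl)amino]-2-oxoethyl}phosphonate
Product: 13 (2E)-3-[2,4-bis(methoxymethoxy)phenyl]-N-methoxy-N-methylprop-2-enamide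
Conditions: NaH, THF, 0 → 25 °C
Reagents that add atoms: none
Why: Horner–Wadsworth–Emmons olefination with a stabilised phosphonate carbanion should deliver the E-configured cinnamoyl Weinreb amide.

Step 8
Reactants: 9 3-[(2R,3S)-4-[(tert-butyldimethylsilyl)oxy]-3-methyl-2-(3-methylbut-2-en-1-yl)butyl]-4-hydroxy-6-methyl-2H-pyran-2-one; 13 (2E)-3-[2,4-bis(methoxymethoxy)phenyl]-N-methoxy-N-methylprop-2-enamide
Product: 14 6-[(3E)-4-[2,4-bis(methoxymethoxy)phenyl]-2-oxobut-3-en-1-yl]-3-[(2R,3S)-4-[(tert-butyldimethylsilyl)oxy]-3-methyl-2-(3-methylbut-2-en-1-yl)butyl]-4-hydroxy-2H-pyran-2-one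
Conditions: LiN(iPr)2 (2.3 equiv), THF, −78 °C; then 13, −78 → −20 °C; cold 1 M HCl to pH 3
Reagents that add atoms: none
Why: Double deprotonation of the 4-hydroxy-6-methyl-2-pyrone gives a dianion whose 6-methylene carbanion acylates the Weinreb amide by 1,2-addition (Claisen-type acylation), and the chelated tetrahedral adduct prevents a second addition.

Step 9
Reactants: 14 6-[(3E)-4-[2,4-bis(methoxymethoxy)phenyl]-2-oxobut-3-en-1-yl]-3-[(2R,3S)-4-[(tert-butyldimethylsilyl)oxy]-3-methyl-2-(3-methylbut-2-en-1-yl)butyl]-4-hydroxy-2H-pyran-2-one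
Product: 16 (2E)-3-[2,4-bis(methoxymethoxy)phenyl]-1-{3-[(2R,3S)-4-[(tert-butyldimethylsilyl)oxy]-3-methyl-2-(3-methylbut-2-en-1-yl)butyl]-2,4,6-trihydroxyphenyl}prop-2-en-1-one, via triketo ester 15 (not isolated)
Conditions: Mg(OMe)2 (6 equiv), MeOH, reflux; then cold 1 M HCl to pH 3
Reagents that add atoms: none
Why: Methoxide delivered by Mg(OMe)2 adds to the lactone carbonyl of 14 and opens the pyrone to the magnesium-chelated triketo ester 15, whose methylene between the C5 and C7 ketones attacks the ester carbonyl; loss of methoxide and two enolisations then give the arene, so the carbons that become C4a and C8a are joined. The closest known reaction is the Mg(OMe)2-mediated Claisen-type cyclisation of 6-(2-oxoalkyl)-4-hydroxy-2-pyrones and of 3,5,7-triketo esters to acylphloroglucinols, the laboratory counterpart of the chalcone synthase folding. Ring A closes in a 6-exo-trig (enolexo) mode, the ester carbonyl lying outside the new ring. No stereocentre is formed, and the two side-chain centres are not α to any carbonyl group, so they cannot epimerise. The step needs Claisen in preference to aldol folding: the rival donor carbon is tertiary and carries the branched chain, the styryl ketone is enolised within the chelate and therefore a poor acceptor, and methoxide in place of hydroxide keeps the ester as the acylating end. The product leaves the flask as a magnesium polyphenoxide that is too electron-rich to add to its own enone, and the cold acidic quench with immediate use in step 10 is meant to keep ring C open.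

Step 10
Reactants: 16 (2E)-3-[2,4-bis(methoxymethoxy)phenyl]-1-{3-[(2R,3S)-4-[(tert-butyldimethylsilyl)oxy]-3-methyl-2-(3-methylbut-2-en-1-yl)butyl]-2,4,6-trihydroxyphenyl}prop-2-en-1-one
Product: 17 (2E)-3-[2,4-bis(methoxymethoxy)phenyl]-1-{3-[(2R,3S)-4-[(tert-butyldimethylsilyl)oxy]-3-methyl-2-(3-methylbut-2-en-1-yl)butyl]-2-hydroxy-4,6-bis(methoxymethoxy)phenyl}prop-2-en-1-one
Conditions: MOMCl (2.1 equiv), iPr2NEt, CH2Cl2, −10 → 0 °C
Reagents that add atoms: chloromethyl methyl ether, COCCl
Why: Base-mediated O-alkylation should take the non-chelated para hydroxyl first and then the ortho hydroxyl beside the ring hydrogen, leaving free the hydrogen-bonded hydroxyl wedged between the branched chain and the carbonyl, as in the partial etherification of 3-alkyl-2,4,6-trihydroxyaryl ketones.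

Step 11
Reactants: 17 (2E)-3-[2,4-bis(methoxymethoxy)phenyl]-1-{3-[(2R,3S)-4-[(tert-butyldimethylsilyl)oxy]-3-methyl-2-(3-methylbut-2-en-1-yl)butyl]-2-hydroxy-4,6-bis(methoxymethoxy)phenyl}prop-2-en-1-one
Product: 18 (2S)-2-[2,4-bis(methoxymethoxy)phenyl]-8-[(2R,3S)-4-[(tert-butyldimethylsilyl)oxy]-3-methyl-2-(3-methylbut-2-en-1-yl)butyl]-5,7-bis(methoxymethoxy)-2,3-dihydro-4H-chromen-4-one
Conditions: 1-[3,5-bis(trifluoromethyl)phenyl]-3-(6′-methoxycinchonan-9-yl)thiourea (20 mol %, 9-epi series, pseudo-enantiomer giving the 2S flavanone), toluene, 25 °C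
Reagents that add atoms: none
Why: Catalytic asymmetric intramolecular oxa-Michael addition (6-endo-trig) of the single free phenol to the enone, in which the quinuclidine nitrogen activates the phenol and the thiourea binds the carbonyl, so that the phenoxide should add to one face of the β-carbon and C2 is set (2S) by the catalyst, independent of the remote side-chain centres.

Step 12
Reactants: 18 (2S)-2-[2,4-bis(methoxymethoxy)phenyl]-8-[(2R,3S)-4-[(tert-butyldimethylsilyl)oxy]-3-methyl-2-(3-methylbut-2-en-1-yl)butyl]-5,7-bis(methoxymethoxy)-2,3-dihydro-4H-chromen-4-one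
Product: 19 (2S)-2-(2,4-dihydroxyphenyl)-5,7-dihydroxy-8-[(2R,3S)-4-hydroxy-3-methyl-2-(3-methylbut-2-en-1-yl)butyl]-2,3-dihydro-4H-chromen-4-one
Conditions: HCl (1.25 M in MeOH), 25 → 40 °C
Reagents that add atoms: none
Why: Acid-catalysed methanolysis (transacetalisation and desilylation) removes the four aryl methoxymethyl ethers and the primary silyl ether under conditions mild enough that the C2 centre and the trisubstituted alkene should survive.

**Compound list**

1 | (S)-4-methyloxolan-2-one | O=C1C[C@H](C)CO1 | starting material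
2 | prenyl bromide (1-bromo-3-methylbut-2-ene) | CC(C)=CCBr | starting material
3 | (3S,4S)-4-methyl-3-(3-methylbut-2-en-1-yl)oxolan-2-one | CC(C)=CC[C@H](C1=O)[C@H](C)CO1 | intermediate
4 | (2S,3S)-4-hydroxy-N-methoxy-N,3-dimethyl-2-(3-methylbut-2-en-1-yl)butanamide | CC(C)=CC[C@H](C(=O)N(C)OC)[C@H](C)CO | intermediate
5 | (2S,3S)-4-[(tert-butyldimethylsilyl)oxy]-N-methoxy-N,3-dimethyl-2-(3-methylbut-2-en-1-yl)butanamide | CC(C)=CC[C@H](C(=O)N(C)OC)[C@H](C)CO[Si](C)(C)C(C)(C)C | intermediate
6 | (2S,3S)-4-[(tert-butyldimethylsilyl)oxy]-3-methyl-2-(3-methylbut-2-en-1-yl)butanal | CC(C)=CC[C@H](C=O)[C@H](C)CO[Si](C)(C)C(C)(C)C | intermediate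
7 | 4-hydroxy-6-methyl-2H-pyran-2-one | CC1=CC(O)=CC(=O)O1 | starting material
8 | 3-[(2R,3S)-4-[(tert-butyldimethylsilyl)oxy]-3-methyl-2-(3-methylbut-2-en-1-yl)butylidene]-6-methyl-2H-pyran-2,4(3H)-dione (alkene geometry open; not isolated) | CC(C)=CC[C@H](C=C1C(=O)C=C(C)OC1=O)[C@H](C)CO[Si](C)(C)C(C)(C)C | intermediate
9 | 3-[(2R,3S)-4-[(tert-butyldimethylsilyl)oxy]-3-methyl-2-(3-methylbut-2-en-1-yl)butyl]-4-hydroxy-6-methyl-2H-pyran-2-one | CC(C)=CC[C@H](CC1=C(O)C=C(C)OC1=O)[C@H](C)CO[Si](C)(C)C(C)(C)C | intermediate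
10 | 2,4-dihydroxybenzaldehyde | O=Cc1ccc(O)cc1O | starting material
11 | 2,4-bis(methoxymethoxy)benzaldehyde | COCOc1ccc(C=O)c(OCOC)c1 | intermediate
12 | diethyl {2-[methoxy(methyl)amino]-2-oxoethyl}phosphonate | CCOP(=O)(CC(=O)N(C)OC)OCC | starting material
13 | (2E)-3-[2,4-bis(methoxymethoxy)phenyl]-N-methoxy-N-methylprop-2-enamide | COCOc1ccc(/C=C/C(=O)N(C)OC)c(OCOC)c1 | intermediate
14 | 6-[(3E)-4-[2,4-bis(methoxymethoxy)phenyl]-2-oxobut-3-en-1-yl]-3-[(2R,3S)-4-[(tert-butyldimethylsilyl)oxy]-3-methyl-2-(3-methylbut-2-en-1-yl)butyl]-4-hydroxy-2H-pyran-2-one | CC(C)=CC[C@H](CC1=C(O)C=C(CC(=O)/C=C/c2ccc(OCOC)cc2OCOC)OC1=O)[C@H](C)CO[Si](C)(C)C(C)(C)C | intermediate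
15 | methyl (8E)-9-[2,4-bis(methoxymethoxy)phenyl]-2-[(2R,3S)-4-[(tert-butyldimethylsilyl)oxy]-3-methyl-2-(3-methylbut-2-en-1-yl)butyl]-3,5,7-trioxonon-8-enoate (magnesium chelate; ester α-carbon unassigned; not isolated) | CC(C)=CC[C@H](CC(C(=O)OC)C(=O)CC(=O)CC(=O)/C=C/c1ccc(OCOC)cc1OCOC)[C@H](C)CO[Si](C)(C)C(C)(C)C | intermediate
16 | (2E)-3-[2,4-bis(methoxymethoxy)phenyl]-1-{3-[(2R,3S)-4-[(tert-butyldimethylsilyl)oxy]-3-methyl-2-(3-methylbut-2-en-1-yl)butyl]-2,4,6-trihydroxyphenyl}prop-2-en-1-one | CC(C)=CC[C@H](Cc1c(O)cc(O)c(C(=O)/C=C/c2ccc(OCOC)cc2OCOC)c1O)[C@H](C)CO[Si](C)(C)C(C)(C)C | intermediate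
17 | (2E)-3-[2,4-bis(methoxymethoxy)phenyl]-1-{3-[(2R,3S)-4-[(tert-butyldimethylsilyl)oxy]-3-methyl-2-(3-methylbut-2-en-1-yl)butyl]-2-hydroxy-4,6-bis(methoxymethoxy)phenyl}prop-2-en-1-one | CC(C)=CC[C@H](Cc1c(OCOC)cc(OCOC)c(C(=O)/C=C/c2ccc(OCOC)cc2OCOC)c1O)[C@H](C)CO[Si](C)(C)C(C)(C)C | intermediate
18 | (2S)-2-[2,4-bis(methoxymethoxy)phenyl]-8-[(2R,3S)-4-[(tert-butyldimethylsilyl)oxy]-3-methyl-2-(3-methylbut-2-en-1-yl)butyl]-5,7-bis(methoxymethoxy)-2,3-dihydro-4H-chromen-4-one | CC(C)=CC[C@H](Cc1c(OCOC)cc(OCOC)c2c1O[C@H](c1ccc(OCOC)cc1OCOC)CC2=O)[C@H](C)CO[Si](C)(C)C(C)(C)C | intermediate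
19 | (2S)-2-(2,4-dihydroxyphenyl)-5,7-dihydroxy-8-[(2R,3S)-4-hydroxy-3-methyl-2-(3-methylbut-2-en-1-yl)butyl]-2,3-dihydro-4H-chromen-4-one | CC(C)=CC[C@H](Cc1c(O)cc(O)c2c1O[C@H](c1ccc(O)cc1O)CC2=O)[C@H](C)CO | target

**Summary**

Total step count: 12.
Longest linear sequence: 10 steps (steps 1–5 and 8–12, from lactone 1); ring B is prepared in a two-step branch (steps 6 and 7).

**Steps most likely to fail**

Step 11. Facial selectivity of the phenoxide addition may be poor on this electron-rich, ortho-substituted enone, and reversible ring opening under the basic catalyst may erode whatever selectivity is reached. The fallback sets out from chalcone 17 and gives up catalyst control in favour of separation and recycling. Closure with NaOAc in refluxing ethanol should give flavanone 18 together with its C2 epimer, (2R)-2-[2,4-bis(methoxymethoxy)phenyl]-8-[(2R,3S)-4-[(tert-butyldimethylsilyl)oxy]-3-methyl-2-(3-methylbut-2-en-1-yl)butyl]-5,7-bis(methoxymethoxy)-2,3-dihydro-4H-chromen-4-one F1. Because the side chain carries two fixed centres, the two are diastereomers and would be separated by preparative HPLC on a chiral stationary phase. F1 would be put back into the same base-mediated equilibrium with 17 and 18 and separated again, so that the material rejoins the route at 18.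

Step 9. Methoxide or an enolate oxygen of the opened chain may add to the styryl ketone, aldol-type folding may compete, and ring C may close through either ortho hydroxyl during work-up or during the protection of step 10. The fallback sets out from pyrone 9 and builds the arene before the enone exists. The dianion of 9 (LiN(iPr)2, THF, −78 °C) would be acylated with N-methoxy-N-methylacetamide to 3-[(2R,3S)-4-[(tert-butyldimethylsilyl)oxy]-3-methyl-2-(3-methylbut-2-en-1-yl)butyl]-4-hydroxy-6-(2-oxopropyl)-2H-pyran-2-one F2. The same Mg(OMe)2 cyclisation, here on the substrate type for which it is best established, should give 1-{3-[(2R,3S)-4-[(tert-butyldimethylsilyl)oxy]-3-methyl-2-(3-methylbut-2-en-1-yl)butyl]-2,4,6-trihydroxyphenyl}ethan-1-one F3. Partial etherification (MOMCl, iPr2NEt, CH2Cl2) would then give 1-{3-[(2R,3S)-4-[(tert-butyldimethylsilyl)oxy]-3-methyl-2-(3-methylbut-2-en-1-yl)butyl]-2-hydroxy-4,6-bis(methoxymethoxy)phenyl}ethan-1-one F4, at a stage where no ring closure can interfere and regioisomers can be removed. Claisen–Schmidt condensation of F4 with aldehyde 11 (KOH, EtOH, 25 °C) returns to the route at chalcone 17, so steps 7, 8 and 10 are bypassed as well.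

Step 5. The aldehyde α-centre may epimerise through enamine or dienol formation before hydride transfer, and the doubly branched aldehyde may condense sluggishly. The fallback sets out from aldehyde 6 and replaces the condensation by an SN2 alkylation followed by construction of the pyrone.
- Reduction with NaBH4 in MeOH at 0 °C should give (2S,3S)-4-[(tert-butyldimethylsilyl)oxy]-3-methyl-2-(3-methylbut-2-en-1-yl)butan-1-ol F5.
- I2, PPh3 and imidazole in CH2Cl2 would convert it into tert-butyl{[(2S,3S)-3-(iodomethyl)-2,6-dimethylhept-5-en-1-yl]oxy}dimethylsilane F6.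
- The sodium enolate of methyl acetoacetate (NaH, THF/DMF, 60 °C) would be alkylated by F6 to methyl 2-[(2R,3S)-4-[(tert-butyldimethylsilyl)oxy]-3-methyl-2-(3-methylbut-2-en-1-yl)butyl]-3-oxobutanoate F7.
- Its dianion (NaH, then n-BuLi, THF, 0 °C) would be acetylated at the terminal carbon with N-methoxy-N-methylacetamide to methyl 2-[(2R,3S)-4-[(tert-butyldimethylsilyl)oxy]-3-methyl-2-(3-methylbut-2-en-1-yl)butyl]-3,5-dioxohexanoate F8.
- Lactonisation with 1,8-diazabicyclo[5.4.0]undec-7-ene in refluxing toluene returns to the route at pyrone 9, with no epimerisable centre next to a carbonyl group at any point.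

Further compounds
F1 | step 11 | (2R)-2-[2,4-bis(methoxymethoxy)phenyl]-8-[(2R,3S)-4-[(tert-butyldimethylsilyl)oxy]-3-methyl-2-(3-methylbut-2-en-1-yl)butyl]-5,7-bis(methoxymethoxy)-2,3-dihydro-4H-chromen-4-one | CC(C)=CC[C@H](Cc1c(OCOC)cc(OCOC)c2c1O[C@@H](c1ccc(OCOC)cc1OCOC)CC2=O)[C@H](C)CO[Si](C)(C)C(C)(C)C
F2 | step 9 | 3-[(2R,3S)-4-[(tert-butyldimethylsilyl)oxy]-3-methyl-2-(3-methylbut-2-en-1-yl)butyl]-4-hydroxy-6-(2-oxopropyl)-2H-pyran-2-one | CC(C)=CC[C@H](CC1=C(O)C=C(CC(C)=O)OC1=O)[C@H](C)CO[Si](C)(C)C(C)(C)C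
F3 | step 9 | 1-{3-[(2R,3S)-4-[(tert-butyldimethylsilyl)oxy]-3-methyl-2-(3-methylbut-2-en-1-yl)butyl]-2,4,6-trihydroxyphenyl}ethan-1-one | CC(C)=CC[C@H](Cc1c(O)cc(O)c(C(C)=O)c1O)[C@H](C)CO[Si](C)(C)C(C)(C)C
F4 | step 9 | 1-{3-[(2R,3S)-4-[(tert-butyldimethylsilyl)oxy]-3-methyl-2-(3-methylbut-2-en-1-yl)butyl]-2-hydroxy-4,6-bis(methoxymethoxy)phenyl}ethan-1-one | CC(C)=CC[C@H](Cc1c(OCOC)cc(OCOC)c(C(C)=O)c1O)[C@H](C)CO[Si](C)(C)C(C)(C)C
F5 | step 5 | (2S,3S)-4-[(tert-butyldimethylsilyl)oxy]-3-methyl-2-(3-methylbut-2-en-1-yl)butan-1-ol | CC(C)=CC[C@H](CO)[C@H](C)CO[Si](C)(C)C(C)(C)C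
F6 | step 5 | tert-butyl{[(2S,3S)-3-(iodomethyl)-2,6-dimethylhept-5-en-1-yl]oxy}dimethylsilane | CC(C)=CC[C@H](CI)[C@H](C)CO[Si](C)(C)C(C)(C)C
F7 | step 5 | methyl 2-[(2R,3S)-4-[(tert-butyldimethylsilyl)oxy]-3-methyl-2-(3-methylbut-2-en-1-yl)butyl]-3-oxobutanoate | CC(C)=CC[C@H](CC(C(C)=O)C(=O)OC)[C@H](C)CO[Si](C)(C)C(C)(C)C
F8 | step 5 | methyl 2-[(2R,3S)-4-[(tert-butyldimethylsilyl)oxy]-3-methyl-2-(3-methylbut-2-en-1-yl)butyl]-3,5-dioxohexanoate | CC(C)=CC[C@H](CC(C(=O)CC(C)=O)C(=O)OC)[C@H](C)CO[Si](C)(C)C(C)(C)C
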